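**Retrosynthetic overview**
- The depside ester is cut at the aryl C–O bond on ring A (C4–O), not at the acyl C–O bond. The route rests on this feature: the ester carbonyl carbon of ring B lies between C2–OMe and C6–propyl, whereas C4 of ring A has only hydrogen on C3 and C5.
- This gives 2,4-dimethoxy-6-propylbenzoic acid (ring B) and a ring A arylboronic acid carrying a tert-butyl ester at C1, a MOM ether at C2 and propyl at C6; they are joined by copper-mediated oxidative O-arylation.
- Ring A: 6-methylsalicylic acid → tert-butyl ester → MOM ether → lateral lithiation and ethylation (methyl to propyl) → sterically governed C–H borylation at C4 → boronic acid.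
- Ring B: divarinol → dimethyl ether → formylation → oxidation to the acid. Both benzene rings are bought; no ring is formed. Acid removes the tert-butyl and MOM groups at the end.

Key step: step 9

Remark: the target has no stereocentre, so no stereocontrol is needed; Cu(OTf)2 is taken as substoichiometric with air as terminal oxidant, and the ring A boronic acid is used in excess over the ring B acid.

**Route**

Step 1
Reactants: 1 5-propylbenzene-1,3-diol (divarinol)
Product: 2 1,3-dimethoxy-5-propylbenzene
Conditions: MeI, K2CO3, acetone, reflux
Reagents that add atoms: iodomethane, CI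
Why: Twofold Williamson ether synthesis, in which both phenoxides formed by K2CO3 are methylated by SN2 attack on iodomethane and no other nucleophilic site is present.

Step 2
Reactants: 2 1,3-dimethoxy-5-propylbenzene
Product: 4 2,4-dimethoxy-6-propylbenzaldehyde, via iminium salt 3 (not isolated)
Conditions: POCl3, DMF, 0 → 70 °C; then H2O, 0 °C → rt
Reagents that add atoms: N,N-dimethylformamide, CN(C)C=O; water, O
Why: Vilsmeier–Haack formylation, in which the chloroiminium ion attacks the ring carbon para to one methoxy and ortho to the other (two equivalent sites) in preference to the more crowded carbon between the two methoxy groups, and water hydrolyses iminium salt 3 to the aldehyde.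

Step 3
Reactants: 4 2,4-dimethoxy-6-propylbenzaldehyde
Product: 5 2,4-dimethoxy-6-propylbenzoic acid
Conditions: NaClO2, NaH2PO4, 2-methyl-2-butene, t-BuOH/H2O, 0 °C → rt
Reagents that add atoms: sodium chlorite, [Na+].[O-]Cl=O
Why: Pinnick oxidation, in which chlorous acid adds to the aldehyde and fragments to the carboxylic acid and HOCl, which 2-methyl-2-butene traps before it can chlorinate the electron-rich ring.

Step 4
Reactants: 6 2-hydroxy-6-methylbenzoic acid (6-methylsalicylic acid)
Product: 7 tert-butyl 2-hydroxy-6-methylbenzoate
Conditions: Me2NCH(O-t-Bu)2, toluene, 80 °C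
Reagents that add atoms: N,N-dimethylformamide di-tert-butyl acetal, CN(C)C(OC(C)(C)C)OC(C)(C)C
Why: Esterification by O-alkylation with a formamide acetal, in which the acid protonates the acetal and the carboxylate oxygen is tert-butylated, so the crowded carbonyl carbon is not attacked and the hydrogen-bonded phenol reacts far more slowly.

Step 5
Reactants: 7 tert-butyl 2-hydroxy-6-methylbenzoate
Product: 9 tert-butyl 2-(methoxymethoxy)-6-methylbenzoate, via sodium phenoxide 8 (not isolated)
Conditions: NaH, DMF, 0 °C; then MOMCl, 0 °C → rt
Reagents that add atoms: chloromethyl methyl ether, COCCl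
Why: Williamson-type O-alkylation, in which NaH breaks the intramolecular hydrogen bond by forming phenoxide 8, which displaces chloride from MOMCl.

Step 6
Reactants: 9 tert-butyl 2-(methoxymethoxy)-6-methylbenzoate; 10 iodoethane
Product: 12 tert-butyl 2-(methoxymethoxy)-6-propylbenzoate, via benzyllithium 11 (not isolated)
Conditions: LiN(i-Pr)2 (1.2 equiv), THF, −78 °C; then EtI, −78 → −20 °C
Reagents that add atoms: none
Why: Lateral (benzylic) lithiation of an ortho-toluate, in which the amide base removes a methyl proton to give anion 11 stabilised by the ester, the bulky tert-butyl ester resists self-condensation at −78 °C, and SN2 alkylation by iodoethane extends methyl to propyl.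

Step 7
Reactants: 12 tert-butyl 2-(methoxymethoxy)-6-propylbenzoate; 13 bis(pinacolato)diboron
Product: 14 tert-butyl 2-(methoxymethoxy)-6-propyl-4-(4,4,5,5-tetramethyl-1,3,2-dioxaborolan-2-yl)benzoate
Conditions: [Ir(OMe)(cod)]2 (1.5 mol %), 4,4'-di-tert-butyl-2,2'-bipyridine (3 mol %), cyclohexane, 80 °C
Reagents that add atoms: none
Why: Iridium-catalysed aromatic C–H borylation under steric control, in which the bulky tris(boryl)iridium bipyridine catalyst avoids C–H bonds next to a substituent, and C4 is the only ring C–H flanked by two hydrogens (C3 adjoins OMOM, C5 adjoins propyl) while the ester has no ortho C–H to direct.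

Step 8
Reactants: 14 tert-butyl 2-(methoxymethoxy)-6-propyl-4-(4,4,5,5-tetramethyl-1,3,2-dioxaborolan-2-yl)benzoate
Product: 15 [4-(tert-butoxycarbonyl)-3-(methoxymethoxy)-5-propylphenyl]boronic acid
Conditions: NaIO4, NH4OAc, acetone/H2O, rt
Reagents that add atoms: water, O
Why: Oxidative hydrolysis of a pinacol boronate, in which the ester equilibrates with boronic acid and pinacol in buffered aqueous acetone and periodate cleaves the diol to acetone, driving the hydrolysis without acid that would touch the MOM ether or the tert-butyl ester.

Step 9
Reactants: 5 2,4-dimethoxy-6-propylbenzoic acid; 15 [4-(tert-butoxycarbonyl)-3-(methoxymethoxy)-5-propylphenyl]boronic acid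
Product: 16 tert-butyl 4-[(2,4-dimethoxy-6-propylbenzoyl)oxy]-2-(methoxymethoxy)-6-propylbenzoate
Conditions: Cu(OTf)2 (0.4 equiv), urea (1 equiv), 15 (1.5 equiv), EtOAc, 60 °C, open to air
Reagents that add atoms: none
Why: The carboxylate of 5 binds divalent copper, the aryl group of 15 moves from boron to copper (transmetalation), the divalent copper aryl carboxylate is oxidised to trivalent copper, and C–O reductive elimination releases aryl ester 16 and monovalent copper, which air returns to divalent copper. The closest known reaction type is the Chan–Lam esterification of carboxylic acids with arylboronic acids mediated by Cu(OTf)2 and urea. No ring is closed and no stereocentre is formed. The step needs C–O bond formation at the carboxylate oxygen and site fidelity on ring A: the new bond is made at C4 of ring A, whose neighbours C3 and C5 carry only hydrogen, so the carbonyl carbon of 5, crowded by C2–OMe and C6–propyl, is never attacked. The position is dictated by the carbon–boron bond, and the MOM ether and tert-butyl ester leave 15 without a free O–H that could be arylated instead. Urea tempers the acidity of the copper triflate so the acid-labile groups should persist, and the excess of 15 offsets protodeboronation.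

Step 10
Reactants: 16 tert-butyl 4-[(2,4-dimethoxy-6-propylbenzoyl)oxy]-2-(methoxymethoxy)-6-propylbenzoate
Product: 17 4-[(2,4-dimethoxy-6-propylbenzoyl)oxy]-2-hydroxy-6-propylbenzoic acid
Conditions: TFA/CH2Cl2 (1:3), H2O (5 equiv), 0 °C → rt
Reagents that add atoms: none
Why: Acidolysis, in which the protonated tert-butyl ester loses 2-methylpropene by an E1 path and the MOM acetal hydrolyses to the phenol, formaldehyde and methanol, while the aryl ester between rings A and B and the methyl ethers are stable to TFA at room temperature.

**Compound list**
1 | 5-propylbenzene-1,3-diol (divarinol) | CCCc1cc(O)cc(O)c1 | starting material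
2 | 1,3-dimethoxy-5-propylbenzene | CCCc1cc(OC)cc(OC)c1 | intermediate
3 | N-[(2,4-dimethoxy-6-propylphenyl)methylidene]-N-methylmethanaminium dichlorophosphate (not isolated) | CCCc1cc(OC)cc(OC)c1C=[N+](C)C.[O-]P(=O)(Cl)Cl | intermediate
4 | 2,4-dimethoxy-6-propylbenzaldehyde | CCCc1cc(OC)cc(OC)c1C=O | intermediate
5 | 2,4-dimethoxy-6-propylbenzoic acid | CCCc1cc(OC)cc(OC)c1C(=O)O | intermediate
6 | 2-hydroxy-6-methylbenzoic acid (6-methylsalicylic acid) | Cc1cccc(O)c1C(=O)O | starting material
7 | tert-butyl 2-hydroxy-6-methylbenzoate | Cc1cccc(O)c1C(=O)OC(C)(C)C | intermediate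
8 | sodium 2-(tert-butoxycarbonyl)-3-methylphenolate (not isolated) | Cc1cccc([O-])c1C(=O)OC(C)(C)C.[Na+] | intermediate
9 | tert-butyl 2-(methoxymethoxy)-6-methylbenzoate | Cc1cccc(OCOC)c1C(=O)OC(C)(C)C | intermediate
10 | iodoethane | CCI | starting material
11 | [2-(tert-butoxycarbonyl)-3-(methoxymethoxy)benzyl]lithium (not isolated) | [Li]Cc1cccc(OCOC)c1C(=O)OC(C)(C)C | intermediate
12 | tert-butyl 2-(methoxymethoxy)-6-propylbenzoate | CCCc1cccc(OCOC)c1C(=O)OC(C)(C)C | intermediate
13 | bis(pinacolato)diboron | CC1(C)OB(B2OC(C)(C)C(C)(C)O2)OC1(C)C | starting material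
14 | tert-butyl 2-(methoxymethoxy)-6-propyl-4-(4,4,5,5-tetramethyl-1,3,2-dioxaborolan-2-yl)benzoate | CCCc1cc(B2OC(C)(C)C(C)(C)O2)cc(OCOC)c1C(=O)OC(C)(C)C | intermediate
15 | [4-(tert-butoxycarbonyl)-3-(methoxymethoxy)-5-propylphenyl]boronic acid | CCCc1cc(B(O)O)cc(OCOC)c1C(=O)OC(C)(C)C | intermediate
16 | tert-butyl 4-[(2,4-dimethoxy-6-propylbenzoyl)oxy]-2-(methoxymethoxy)-6-propylbenzoate | CCCc1cc(OC(=O)c2c(CCC)cc(OC)cc2OC)cc(OCOC)c1C(=O)OC(C)(C)C | intermediate
17 | 4-[(2,4-dimethoxy-6-propylbenzoyl)oxy]-2-hydroxy-6-propylbenzoic acid | CCCc1cc(OC(=O)c2c(CCC)cc(OC)cc2OC)cc(O)c1C(=O)O | target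

**Step count**
Total: 10 steps. Longest linear sequence: 7 steps (steps 4 to 10, from 6-methylsalicylic acid); the ring B branch is 3 steps (steps 1 to 3) before the union.

**Steps most likely to fail**

Step 9. Aryl transfer to the crowded copper carboxylate may be slower than protodeboronation or oxidative hydroxylation of the boronic acid. The Lewis-acidic copper triflate may also strip the MOM or tert-butyl group and so expose nucleophiles that compete, and copper may protodecarboxylate the electron-rich acid. The fallback makes the same ester by acylation of a single free phenol, with the oxygen still placed by the boron. It sets out from 14 and 5: oxidation of the C–B bond of 14 (H2O2, NaOH, THF/H2O, 0 °C) should give tert-butyl 4-hydroxy-2-(methoxymethoxy)-6-propylbenzoate F1. Acid 5 is converted by (COCl)2 and catalytic DMF in CH2Cl2 into 2,4-dimethoxy-6-propylbenzoyl chloride F2. Acylation of F1 with F2 (Et3N, DMAP, CH2Cl2, rt to reflux) should then give 16, where the route is rejoined.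

Step 6. The benzylic anion may add to the ester of unreacted 9 (self-condensation), the product may be deprotonated and ethylated a second time, or deprotonation may be incomplete. The fallback builds the propyl chain by substitution at a benzylic halide. It sets out from 9: radical bromination (NBS, catalytic AIBN, PhCF3, 80 °C) should give tert-butyl 2-(bromomethyl)-6-(methoxymethoxy)benzoate F3. Copper-catalysed coupling of F3 with EtMgBr (Li2CuCl4 catalytic, THF, −78 → 0 °C) should then give 12, where the route is rejoined.

Step 2. Formylation may occur partly at the carbon between the two methoxy groups and give an isomer mixture that is hard to separate; the chlorite oxidation that follows may also chlorinate the activated ring. The fallback installs the carboxyl carbon through a regioselective halogenation and a carboxylation. It sets out from 2: NBS in MeCN at 0 °C should brominate para to one methoxy group to give 2-bromo-1,5-dimethoxy-3-propylbenzene F4. Bromine–lithium exchange (n-BuLi, THF, −78 °C) gives (2,4-dimethoxy-6-propylphenyl)lithium F5, CO2 converts it into lithium 2,4-dimethoxy-6-propylbenzoate F6, and aqueous HCl liberates 5, where the route is rejoined.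

**Further compounds**
F1 | step 9 | tert-butyl 4-hydroxy-2-(methoxymethoxy)-6-propylbenzoate | CCCc1cc(O)cc(OCOC)c1C(=O)OC(C)(C)C
F2 | step 9 | 2,4-dimethoxy-6-propylbenzoyl chloride | CCCc1cc(OC)cc(OC)c1C(=O)Cl
F3 | step 6 | tert-butyl 2-(bromomethyl)-6-(methoxymethoxy)benzoate | BrCc1cccc(OCOC)c1C(=O)OC(C)(C)C
F4 | step 2 | 2-bromo-1,5-dimethoxy-3-propylbenzene | CCCc1cc(OC)cc(OC)c1Br
F5 | step 2 | (2,4-dimethoxy-6-propylphenyl)lithium | [Li]c1c(CCC)cc(OC)cc1OC
F6 | step 2 | lithium 2,4-dimethoxy-6-propylbenzoate | CCCc1cc(OC)cc(OC)c1C(=O)[O-].[Li+]
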